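**Retrosynthetic overview**
- Feature: in the five-membered lactam ring of the oxindole (N1–C2–C3–C3a–C7a), the carbonyl carbon C2 is bonded only to N1 and to the stereogenic C3. It is therefore a one-carbon unit. Cutting C2–N1 and C2–C3 releases CO and leaves an (E)-2-aminostyryl pyrazinone, whose alkene carbon next to the aniline ring becomes C3.
- The alkene (future C3–CH2 bond) is cut by a Heck disconnection. This gives 2-prenyl-6-vinylaniline and a 6-bromo-5-methoxy-3-methylpyrazine that carries the pyrazinone oxygen as a 2-(trimethylsilyl)ethyl ether.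
- The bromopyrazine comes from 3-methylpyrazin-2(1H)-one by C5 bromination, O-alkylation, exchange of Br for OMe, and C6 bromination. The vinylaniline comes from 2-bromo-6-iodoaniline by Stille prenylation at C–I and Suzuki vinylation at C–Br.
- Ring order: the benzene and pyrazine rings are bought. The lactam ring is the only ring formed, and it is formed last together with the only stereocentre, so no basic step follows it.

Key step: step 9

Assumption: the sense of induction of the ligand on this new substrate class cannot be derived from precedent. The DTBM-SEGPHOS antipode that furnishes the (S)-product is the one used, and a first run shows which it is.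

Step 1
Reactants: 1 3-methylpyrazin-2(1H)-one
Product: 2 5-bromo-3-methylpyrazin-2(1H)-one
Conditions: NBS (1.05 equiv), DMF, 0 °C to rt
Reagents that add atoms: N-bromosuccinimide, O=C1CCC(=O)N1Br
Why: Electrophilic aromatic bromination: the N1 lone pair pushes through C6=C5, so C5 (para to the carbonyl carbon) is the nucleophilic ring position, and C3 is blocked by the methyl group.

Step 2
Reactants: 2 5-bromo-3-methylpyrazin-2(1H)-one
Product: 3 5-bromo-3-methyl-2-[2-(trimethylsilyl)ethoxy]pyrazine
Conditions: Me3SiCH2CH2OH, PPh3, DIAD, THF, 0 °C to rt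
Reagents that add atoms: 2-(trimethylsilyl)ethanol, C[Si](C)(C)CCO
Why: Mitsunobu reaction: the acidic, electron-poor bromopyrazinone should be alkylated by the primary alkoxyphosphonium ion mainly at oxygen, which restores the aromatic pyrazine needed for step 3, and a minor N1-alkyl isomer would be far more polar and separable on silica.

Step 3
Reactants: 3 5-bromo-3-methyl-2-[2-(trimethylsilyl)ethoxy]pyrazine
Product: 4 5-methoxy-3-methyl-2-[2-(trimethylsilyl)ethoxy]pyrazine
Conditions: NaOMe (3 equiv), CuBr (10 mol %), MeOH/NMP, 100 °C, sealed tube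
Reagents that add atoms: sodium methoxide, C[O-].[Na+]
Why: Copper-assisted nucleophilic aromatic substitution (Ullmann-type ether synthesis): C5–Br lies next to N4 and is unhindered, bromide is a far better leaving group than the alkoxide at C2 (which the C3 methyl group also screens), and the silylethyl ether is inert to methoxide.

Step 4
Reactants: 4 5-methoxy-3-methyl-2-[2-(trimethylsilyl)ethoxy]pyrazine
Product: 5 2-bromo-3-methoxy-5-methyl-6-[2-(trimethylsilyl)ethoxy]pyrazine (Br at C6 in pyrazinone numbering)
Conditions: NBS (1.05 equiv), MeCN, 0 °C to rt, dark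
Reagents that add atoms: N-bromosuccinimide, O=C1CCC(=O)N1Br
Why: Electrophilic aromatic bromination: C6 is the only free ring position and is activated by the ortho methoxy and the para methyl group, while the polar solvent, low temperature and exclusion of light suppress radical bromination of the methyl group.

Step 5
Reactants: 6 2-bromo-6-iodoaniline; 7 tributyl(3-methylbut-2-enyl)stannane
Product: 8 2-bromo-6-(3-methylbut-2-enyl)aniline
Conditions: Pd(PPh3)4 (5 mol %), DMF, 70 °C
Reagents that add atoms: tributyl(3-methylbut-2-enyl)stannane 7, CCCC[Sn](CCCC)(CCCC)CC=C(C)C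
Why: Stille coupling: zerovalent palladium adds to C–I well before C–Br at this temperature, and reductive elimination from the allylpalladium intermediate at its unsubstituted terminus should give the linear prenyl arene rather than the 1,1-dimethylallyl isomer.

Step 6
Reactants: 8 2-bromo-6-(3-methylbut-2-enyl)aniline; 9 2-ethenyl-4,4,5,5-tetramethyl-1,3,2-dioxaborolane
Product: 10 2-ethenyl-6-(3-methylbut-2-enyl)aniline
Conditions: PdCl2(dppf) (3 mol %), K2CO3, 1,4-dioxane/H2O, 85 °C
Reagents that add atoms: 2-ethenyl-4,4,5,5-tetramethyl-1,3,2-dioxaborolane 9, C=CB1OC(C)(C)C(C)(C)O1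
Why: Suzuki–Miyaura vinylation: the remaining C–Br bond couples with the vinylboronate under mild aqueous carbonate conditions that leave the free NH2 group and the prenyl alkene untouched.

Step 7
Reactants: 5 2-bromo-3-methoxy-5-methyl-6-[2-(trimethylsilyl)ethoxy]pyrazine; 10 2-ethenyl-6-(3-methylbut-2-enyl)aniline
Product: 11 2-{(E)-2-[3-methoxy-5-methyl-6-(2-trimethylsilylethoxy)pyrazin-2-yl]ethenyl}-6-(3-methylbut-2-enyl)aniline
Conditions: Pd(OAc)2 (5 mol %), P(o-tol)3 (12 mol %), Et3N, DMF, 95 °C
Reagents that add atoms: none
Why: Mizoroki–Heck reaction: the heteroaryl bromide adds to zerovalent palladium, the vinyl group inserts at its terminal carbon and syn β-hydride elimination gives the E alkene, whereas the trisubstituted prenyl alkene is too hindered to insert and triethylamine is too weak a base for C–N coupling of the aniline.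

Step 8
Reactants: 11 2-{(E)-2-[3-methoxy-5-methyl-6-(2-trimethylsilylethoxy)pyrazin-2-yl]ethenyl}-6-(3-methylbut-2-enyl)aniline
Product: 13 (E)-6-{2-[2-amino-3-(3-methylbut-2-enyl)phenyl]ethenyl}-5-methoxy-3-methylpyrazin-2(1H)-one, via tetrabutylammonium pyrazin-2-olate salt 12 (not isolated)
Conditions: TBAF (3 equiv), THF, rt to 45 °C; then AcOH
Reagents that add atoms: none
Why: Fluoride-induced β-elimination of a 2-silylethyl ether: fluoride attacks silicon, ethene and the stabilised pyrazinolate leave, and acetic acid protonates the salt to the pyrazinone, under conditions to which the methyl ether, both alkenes and the aniline are inert and which are applied before any stereocentre exists.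

Step 9
Reactants: 13 (E)-6-{2-[2-amino-3-(3-methylbut-2-enyl)phenyl]ethenyl}-5-methoxy-3-methylpyrazin-2(1H)-one; 14 carbon monoxide
Product: 15 astepyrazinol B, 6-{[(3S)-7-(3-methylbut-2-enyl)-2-oxo-2,3-dihydro-1H-indol-3-yl]methyl}-5-methoxy-3-methylpyrazin-2(1H)-one
Conditions: Pd(OAc)2 (5 mol %), DTBM-SEGPHOS (6 mol %, the enantiomer that furnishes 3S), TsOH·H2O (15 mol %), CO (30 bar), THF, 60 °C; base-free work-up, neutral silica
Reagents that add atoms: carbon monoxide 14, [C-]#[O+]
Why: Proposed new method: Pd(OAc)2 is reduced under CO and protonated by the sulfonic acid (levelled by the substrate to its anilinium sulfonate) to a cationic bisphosphine hydride of divalent palladium, which adds syn across the C=C bond of 13 with palladium on the carbon bound to the aniline ring; migratory insertion of CO then gives the acylpalladium species, and the ortho NH2 group attacks its carbonyl carbon, so that C2–C3 and C2–N1 are formed and the hydride is released again. The closest known reaction types are the palladium-catalysed cyclocarbonylation of 2-vinylanilines to lactams and the enantioselective Markovnikov hydroaminocarbonylation of terminal vinylarenes with anilines, and what is new is the enantioselective closure on a 1,2-disubstituted aryl/heteroaryl alkene. The lactam ring (N1, C2, C3, C3a, C7a) closes in a 5-exo-trig acyl substitution, a formal (4+1) union of the N1–C7a–C3a–C3 chain with CO. C3 is the only new stereocentre and is fixed when the chiral pocket of the atropisomeric ligand selects the alkene face for hydropalladation, since CO insertion and aminolysis proceed with retention at carbon. The step needs regioselectivity, which the substrate secures because hydropalladation is reversible, the aniline-side alkyl is held as an η3-benzyl unit of the donor ring and as a five-membered C,N-chelate, and its acyl closes a five-membered ring faster than the pyrazinone-side acyl can close a six-membered one; it also needs chemoselectivity, secured by the slow insertion of the trisubstituted prenyl alkene and by the far higher nucleophilicity of the aniline nitrogen compared with the lactam-type N1–H of the pyrazinone. The weakly acidic, base-free medium and the moderate temperature should keep the C3–H lactam from enolising.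

**Compound list**
1 | 3-methylpyrazin-2(1H)-one | Cc1ncc[nH]c1=O | starting material
2 | 5-bromo-3-methylpyrazin-2(1H)-one | Cc1nc(Br)c[nH]c1=O | intermediate
3 | 5-bromo-3-methyl-2-[2-(trimethylsilyl)ethoxy]pyrazine | Cc1nc(Br)cnc1OCC[Si](C)(C)C | intermediate
4 | 5-methoxy-3-methyl-2-[2-(trimethylsilyl)ethoxy]pyrazine | COc1cnc(OCC[Si](C)(C)C)c(C)n1 | intermediate
5 | 2-bromo-3-methoxy-5-methyl-6-[2-(trimethylsilyl)ethoxy]pyrazine | COc1nc(C)c(OCC[Si](C)(C)C)nc1Br | intermediate
6 | 2-bromo-6-iodoaniline | Nc1c(Br)cccc1I | starting material
7 | tributyl(3-methylbut-2-enyl)stannane | CCCC[Sn](CCCC)(CCCC)CC=C(C)C | starting material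
8 | 2-bromo-6-(3-methylbut-2-enyl)aniline | CC(C)=CCc1cccc(Br)c1N | intermediate
9 | 2-ethenyl-4,4,5,5-tetramethyl-1,3,2-dioxaborolane | C=CB1OC(C)(C)C(C)(C)O1 | starting material
10 | 2-ethenyl-6-(3-methylbut-2-enyl)aniline | C=Cc1cccc(CC=C(C)C)c1N | intermediate
11 | 2-{(E)-2-[3-methoxy-5-methyl-6-(2-trimethylsilylethoxy)pyrazin-2-yl]ethenyl}-6-(3-methylbut-2-enyl)aniline | COc1nc(C)c(OCC[Si](C)(C)C)nc1/C=C/c1cccc(CC=C(C)C)c1N | intermediate
12 | tetrabutylammonium (E)-6-{2-[2-amino-3-(3-methylbut-2-enyl)phenyl]ethenyl}-5-methoxy-3-methylpyrazin-2-olate | COc1nc(C)c([O-])nc1/C=C/c1cccc(CC=C(C)C)c1N.CCCC[N+](CCCC)(CCCC)CCCC | intermediate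
13 | (E)-6-{2-[2-amino-3-(3-methylbut-2-enyl)phenyl]ethenyl}-5-methoxy-3-methylpyrazin-2(1H)-one | COc1nc(C)c(=O)[nH]c1/C=C/c1cccc(CC=C(C)C)c1N | intermediate
14 | carbon monoxide | [C-]#[O+] | starting material
15 | astepyrazinol B, (3S) | COc1nc(C)c(=O)[nH]c1C[C@@H]1C(=O)Nc2c(CC=C(C)C)cccc21 | target

**Total step count:** 9
**Longest linear sequence:** 7 (steps 1, 2, 3, 4, 7, 8, 9)

**Steps most likely to fail**

1. **Step 9 (Proposed new method).**
   - What may go wrong: insertion and closure through the pyrazinone-side carbon to a six-membered lactam; weak facial discrimination on the 1,2-disubstituted alkene; hydride-induced migration of the prenyl double bond; slow enolisation of C3–H at the reaction temperature.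
   - Fallback (known chemistry; sets out from 5 and 7, comes back at 15): the C3–CH2 bond is made by condensation instead of making the C2 bonds by carbonylation, and the enantiomer is obtained by resolution.
   - Bromide 5 undergoes bromine–lithium exchange (n-BuLi, THF, −78 °C) to the pyrazinyllithium F1. This is formylated with DMF (aqueous NH4Cl quench) to 3-methoxy-5-methyl-6-[2-(trimethylsilyl)ethoxy]pyrazine-2-carbaldehyde F2.
   - Purchased 7-bromoindolin-2-one F3 is coupled with 7 (Pd(PPh3)4, DMF, 90 °C) to 7-(3-methylbut-2-enyl)indolin-2-one F4.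
   - Knoevenagel condensation of F2 with F4 (catalytic piperidine, EtOH, reflux) gives the 3-ylidene oxindole F5 as an E/Z mixture.
   - NaBH4 in THF/MeOH at 0 °C reduces the polarised exocyclic alkene of F5 in the conjugate sense to the racemic protected oxindole F6, leaving the prenyl group alone.
   - TBAF followed by AcOH, through the tetrabutylammonium salt F7, releases racemic astepyrazinol B F8.
   - Preparative supercritical-fluid chromatography on an amylose carbamate phase separates 15 from its (R)-enantiomer F9. F9 is racemised back to F8 with Et3N in MeOH and recycled.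

2. **Step 4.**
   - What may go wrong: radical bromination in the methyl group, or sluggish substitution on the π-deficient ring.
   - Fallback (sets out from 4, comes back at 5): electrophilic substitution is replaced by directed deprotonative metalation.
   - TMPMgCl·LiCl (THF, −40 °C) should magnesiate C6–H, the ring position flanked by N1 and the coordinating methoxy group, to the pyrazinylmagnesium chloride F10. Quenching with 1,2-dibromo-1,1,2,2-tetrachloroethane gives 5.

3. **Step 7.**
   - What may go wrong: slow oxidative addition at the hindered, donor-substituted bromide; binding of the catalyst by the aniline and pyrazine nitrogens; thermal oligomerisation of the vinylaniline.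
   - Fallback (sets out from 5, 9 and 8, comes back at 11): the roles of the partners are exchanged.
   - Suzuki–Miyaura vinylation of 5 with 9 (PdCl2(dppf), K2CO3, dioxane/H2O, 85 °C) gives 2-ethenyl-3-methoxy-5-methyl-6-[2-(trimethylsilyl)ethoxy]pyrazine F11, an unhindered electron-poor acceptor.
   - Heck coupling of F11 with bromoaniline 8 (Pd2(dba)3, P(t-Bu)3·HBF4, Cy2NMe, dioxane, 100 °C) gives 11. Step 6 is then not needed.

**Further compounds**
F1 | step 9 | {3-methoxy-5-methyl-6-[2-(trimethylsilyl)ethoxy]pyrazin-2-yl}lithium | COc1nc(C)c(OCC[Si](C)(C)C)nc1[Li]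
F2 | step 9 | 3-methoxy-5-methyl-6-[2-(trimethylsilyl)ethoxy]pyrazine-2-carbaldehyde | COc1nc(C)c(OCC[Si](C)(C)C)nc1C=O
F3 | step 9 | 7-bromoindolin-2-one (purchased) | O=C1Cc2cccc(Br)c2N1
F4 | step 9 | 7-(3-methylbut-2-enyl)indolin-2-one | CC(C)=CCc1cccc2c1NC(=O)C2
F5 | step 9 | 3-({3-methoxy-5-methyl-6-[2-(trimethylsilyl)ethoxy]pyrazin-2-yl}methylidene)-7-(3-methylbut-2-enyl)indolin-2-one (E/Z mixture) | COc1nc(C)c(OCC[Si](C)(C)C)nc1C=C1C(=O)Nc2c(CC=C(C)C)cccc21
F6 | step 9 | racemic 3-({3-methoxy-5-methyl-6-[2-(trimethylsilyl)ethoxy]pyrazin-2-yl}methyl)-7-(3-methylbut-2-enyl)indolin-2-one | COc1nc(C)c(OCC[Si](C)(C)C)nc1CC1C(=O)Nc2c(CC=C(C)C)cccc21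
F7 | step 9 | tetrabutylammonium pyrazin-2-olate salt of racemic astepyrazinol B | COc1nc(C)c([O-])nc1CC1C(=O)Nc2c(CC=C(C)C)cccc21.CCCC[N+](CCCC)(CCCC)CCCC
F8 | step 9 | racemic astepyrazinol B | COc1nc(C)c(=O)[nH]c1CC1C(=O)Nc2c(CC=C(C)C)cccc21
F9 | step 9 | (3R)-enantiomer of astepyrazinol B | COc1nc(C)c(=O)[nH]c1C[C@H]1C(=O)Nc2c(CC=C(C)C)cccc21
F10 | step 4 | {3-methoxy-5-methyl-6-[2-(trimethylsilyl)ethoxy]pyrazin-2-yl}magnesium chloride | COc1nc(C)c(OCC[Si](C)(C)C)nc1[Mg]Cl
F11 | step 7 | 2-ethenyl-3-methoxy-5-methyl-6-[2-(trimethylsilyl)ethoxy]pyrazine | COc1nc(C)c(OCC[Si](C)(C)C)nc1C=C
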